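Decide what the next flask gets: more time, or a different charge of coupling partner. Eta is the flask asked about; delta ran earlier at twice its concentration.

| flask | substrate | coupling partner | remark | time |
|---|---|---|---|---|
| eta | 16 mM | 1.2 equiv | the very flask that is asked about, followed so far |  |
| delta | 32 mM | 1.2 equiv | run made earlier |  |
| flask | 16 mM | 1.20 equiv |  | 20 min |

- eta (time / min: substrate / %, target / %): 0.500: 84.3, 13.0; 1.00: 78.7, 17.7; 1.33: 76.8, 20.1; 2.00: 73.5, 22.0; 2.50: 72.1, 23.7
- delta (time / min: substrate / %, target / %): 4.00: 66.1, 26.4; 8.00: 65.4, 26.8; 12.0: 65.2, 27.1; 15.0: 65.2, 27.2; 20.0: 65.3, 26.7

(each reading ± 0.3 percentage points)

1. which holds at 20 min: what has brought the reaction to rest, or that it has not come to rest (all of the substrate has reacted / forward and back rates have come level / it is still moving / the coupling partner has run out first)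
2. share of the substrate used up at 20 min
3. target at 20 min, in percent of the substrate charged
4. side product at 20 min, in percent of the substrate charged
5. over-reaction product at 20 min, in percent of the substrate charged
6. amount of target if the flask were left three thousand times as long, in percent of the substrate charged

- the reaction counts as stopped when no species that holds the substrate changes by six tenths of a point or more over the second half of the time

Delta's substrate reads 65.4% at 8.00 min and 65.3% at 20.0 min, a change below the scatter of 0.3 percentage points, so waiting longer moved delta no further.

Put that plateau on a scale. Let R, the partner's return, be the fraction of substrate used per equivalent of coupling partner charged. A flask in which the whole partner charge is spent, each partner taking one substrate, reads 1; delta reads 0.290, a reading with its scatter. R does not say what stopped delta: a balance and a spent partner could both read so.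

My own reckoning carries R to eta at the same equivalents and gives 34.8% of the substrate used. That assumes R ignores concentration. My decision is to leave the time alone and change the partner charge in the next flask, since that tests R directly.

The forecast says forward and back rates have come level, with 34.8% used (31.5% to 38%), target 27%, side product 5.5%, over-reaction product 2.2%, and 26.5% target after very long standing. Its ground: “The flat, exponential-looking approach fits balance better than partner decay”. Its conversion matches mine, but both rest on the delta plateau, so that is no check.

Eta gives: the coupling partner has run out first, with 33.5% used, target 28.3%, side product 3.27%, over-reaction product 1.91%, and 28.3% target after very long standing.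

    substrate + coupling partner → target (k = 0.450 /M/s)
    substrate + 2 coupling partner → side product (k = 7.30 /M²/s)
    coupling partner + target → over-reaction product (k = 0.150 /M/s)
    2 coupling partner → self-condensation product (k = 1.30 /M/s)

In eta at 0.198 min, self-condensation uses coupling partner 4.3 times as fast as the target step does. By 20.0 min the partner, the limiting reagent despite its excess in the charge, stands at 0.012% of its charge while substrate stands at 67%; eta's R is 0.279. For the neighbour flask with 0.720 equiv of coupling partner, delta's R gives 20.9% used. The computed neighbour uses 26.7%, so its R is 0.371, higher than delta's.

Readings and results were computed with made-up constants, and the scatter is random.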